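**Retrosynthetic overview**
- Feature: ring B is a cyclohexene (C8=C9) whose sp3 carbons run C10 (quaternary)–C5–C6(O)–C7(O). This is the retron of a [4+2] between a 1-oxygenated diene C7=C8–C9=C10 and a C5=C6 dienophile with a latent oxygen on C6 (nitro), tethered through C1–C4 of ring A.
- Target 38 ⇐ PMB removal, triacetylation, desilylation, α-face reduction of the 6-ketone, Nef reaction ⇐ 6α-nitro decalin 32.
- 32 ⇐ intramolecular Diels–Alder of nitro triene 31 (bonds C5–C10 and C6–C7); rings A and B are formed together in this one step.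
- 31 ⇐ Henry condensation at C5 and enol silylation at C7 of dialdehyde 26; C7 comes from methylenation and hydroboration of enone 21.
- The tetrasubstituted C9=C10 alkene ⇐ anti-carbomagnesiation of propargylic alcohol 16 (from (S)-epoxide 12, acetylide, acetaldehyde) with side-chain Grignard reagent 17 (from but-3-yn-1-ol), then methyl coupling for C20.

Key step: step 22

Remark: labdane numbering (C1–C20) is used for all intermediates; TBS = tert-butyldimethylsilyl, PMB = 4-methoxybenzyl.
Remark: O15 is carried as the PMB ether so that it survives fluoride and is removed last, after acetylation.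
Remark: the diene of 31 is 7E,9E by the CIP rules (C1 trans to C8 at C9=C10; silyloxy trans to C9 at C7=C8).
Remark: C8 in 16–26 and the carbinol carbon C5 in 29 and 30 are stereocentres of no consequence (both epimers) and are removed later.

**Side chain (C11–C16)**

Step 1
Reactants: 1 but-3-yn-1-ol
Product: 2 tert-butyl(but-3-yn-1-yloxy)dimethylsilane
Conditions: TBSCl, imidazole, CH2Cl2, 0 °C → rt
Reagents that add atoms: tert-butyldimethylsilyl chloride, CC(C)(C)[Si](C)(C)Cl
Why: Imidazole-promoted silyl ether formation on a primary alcohol is routine and masks the C11 hydroxyl for the organoaluminium step.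

Step 2
Reactants: 2 tert-butyl(but-3-yn-1-yloxy)dimethylsilane
Product: 5 (E)-5-(tert-butyldimethylsilyloxy)-3-methylpent-2-en-1-ol, via alkenylalane 3 (not isolated), via lithium alanate 4 (not isolated)
Conditions: Me3Al, Cp2ZrCl2 (25 mol %), CH2Cl2, 0 °C → rt; then n-BuLi, THF, −78 °C; (CH2O)n, → rt
Reagents that add atoms: trimethylaluminium, C[Al](C)C; formaldehyde (as paraformaldehyde), C=O
Why: Zirconium-catalysed methylalumination (Negishi carboalumination) is a syn addition with methyl on the internal and aluminium on the terminal alkyne carbon, and the alanate is hydroxymethylated with retention, which fixes the 13E alkene.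

Step 3
Reactants: 5 (E)-5-(tert-butyldimethylsilyloxy)-3-methylpent-2-en-1-ol
Product: 6 (E)-tert-butyl{[5-(4-methoxybenzyloxy)-3-methylpent-3-en-1-yl]oxy}dimethylsilane
Conditions: NaH, PMBCl, Bu4NI (cat.), THF–DMF, 0 °C → rt
Reagents that add atoms: 4-methoxybenzyl chloride, COc1ccc(CCl)cc1
Why: Williamson etherification of the allylic alkoxide installs an O15 group that tolerates organomagnesium, fluoride and hydride reagents.

Step 4
Reactants: 6 (E)-tert-butyl{[5-(4-methoxybenzyloxy)-3-methylpent-3-en-1-yl]oxy}dimethylsilane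
Product: 7 (E)-5-(4-methoxybenzyloxy)-3-methylpent-3-en-1-ol
Conditions: TBAF, THF, rt
Reagents that add atoms: none
Why: Fluoride desilylation cleaves the primary silyl ether and leaves the benzylic ether untouched.

Step 5
Reactants: 7 (E)-5-(4-methoxybenzyloxy)-3-methylpent-3-en-1-ol
Product: 8 1-({[(E)-5-bromo-3-methylpent-2-en-1-yl]oxy}methyl)-4-methoxybenzene
Conditions: CBr4, PPh3, CH2Cl2, 0 °C
Reagents that add atoms: carbon tetrabromide, BrC(Br)(Br)Br
Why: Appel bromination converts the primary alcohol into the bromide under neutral conditions.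

**Main line**

Step 6
Reactants: 9 2,2-dimethylpent-4-enal
Product: 10 5,5-dimethoxy-4,4-dimethylpent-1-ene
Conditions: HC(OMe)3, MeOH, p-TsOH (cat.), rt
Reagents that add atoms: trimethyl orthoformate, COC(OC)OC; methanol, CO
Why: Acid-catalysed acetalisation with the orthoformate as water scavenger masks the C5 aldehyde against the later carbanion steps.

Step 7
Reactants: 10 5,5-dimethoxy-4,4-dimethylpent-1-ene
Product: 11 rac-2-(3,3-dimethoxy-2,2-dimethylpropyl)oxirane
Conditions: mCPBA, NaHCO3, CH2Cl2, 0 °C → rt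
Reagents that add atoms: 3-chloroperbenzoic acid, OOC(=O)c1cccc(Cl)c1
Why: Prilezhaev epoxidation of the only alkene, buffered so that the acetal survives.

Step 8
Reactants: 11 rac-2-(3,3-dimethoxy-2,2-dimethylpropyl)oxirane
Product: 12 (S)-2-(3,3-dimethoxy-2,2-dimethylpropyl)oxirane
Conditions: (S,S)-(salen)Co(OAc) (0.5 mol %; salen = N,N'-bis(3,5-di-tert-butylsalicylidene)cyclohexane-1,2-diamine dianion; the catalyst enantiomer that hydrolyses the (R)-epoxide faster), H2O (0.55 equiv), THF, 0 °C → rt
Reagents that add atoms: none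
Why: Hydrolytic kinetic resolution of a terminal epoxide destroys the (R)-enantiomer as its diol and leaves the (S)-epoxide, which sets C2.

Step 9
Reactants: 12 (S)-2-(3,3-dimethoxy-2,2-dimethylpropyl)oxirane
Product: 13 (4R)-7,7-dimethoxy-6,6-dimethylhept-1-yn-4-ol
Conditions: LiC≡CH·H2NCH2CH2NH2, DMSO, rt
Reagents that add atoms: lithium acetylide ethylenediamine complex, [Li+].[C-]#C.NCCN
Why: SN2 opening of the terminal epoxide at its CH2 carbon (C1) by the acetylide leaves C2 untouched and needs no Lewis acid, so the acetal is safe.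

Step 10
Reactants: 13 (4R)-7,7-dimethoxy-6,6-dimethylhept-1-yn-4-ol
Product: 14 (4R)-4-(tert-butyldimethylsilyloxy)-7,7-dimethoxy-6,6-dimethylhept-1-yne
Conditions: TBSCl, imidazole, DMF, rt
Reagents that add atoms: tert-butyldimethylsilyl chloride, CC(C)(C)[Si](C)(C)Cl
Why: Routine silylation of the secondary alcohol gives the C2 silyl ether that later steers the cycloaddition.

Step 11
Reactants: 14 (4R)-4-(tert-butyldimethylsilyloxy)-7,7-dimethoxy-6,6-dimethylhept-1-yne
Product: 16 (6R)-6-(tert-butyldimethylsilyloxy)-9,9-dimethoxy-8,8-dimethylnon-3-yn-2-ol (both carbinol epimers), via lithium acetylide 15 (not isolated)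
Conditions: n-BuLi, THF, −78 °C; then MeCHO, −78 → 0 °C
Reagents that add atoms: acetaldehyde, CC=O
Why: Deprotonation of the terminal alkyne and 1,2-addition to acetaldehyde gives the propargylic alcohol; the new centre C8 forms as both epimers and is oxidised later.

Step 12
Reactants: 16 propargylic alcohol; 8 side-chain bromide
Product: 19 iodo allylic alcohol (9Z; iodine on C10 cis to C8), via Grignard reagent 17 (not isolated), via alkenylmagnesium alkoxide chelate 18 (not isolated)
Conditions: 8, Mg, THF (gives 17, 3 equiv); then 16, CuI (15 mol %), Et2O–THF, 0 → 35 °C; then I2, −40 → 0 °C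
Reagents that add atoms: iodine, II
Why: Copper-catalysed anti-carbomagnesiation of a propargylic alkoxide delivers the alkyl group to the alkyne carbon next to the carbinol (C9) and magnesium to C10 within a five-membered magnesium alkoxide ring, so C11 and C1 end up cis, and iodinolysis of the C–Mg bond goes with retention; the mild temperature limits homoallyl–cyclopropylcarbinyl scrambling of the Grignard reagent.

Step 13
Reactants: 19 iodo allylic alcohol
Product: 20 allylic alcohol with C20 methyl on C10 (9E)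
Conditions: Pd(PPh3)4 (5 mol %), Me2Zn, THF, 0 → 50 °C
Reagents that add atoms: dimethylzinc, C[Zn]C
Why: Negishi cross-coupling of the alkenyl iodide proceeds with retention of geometry and places C20 cis to C8.

Step 14
Reactants: 20 allylic alcohol
Product: 21 enone (C8 methyl ketone, 9E)
Conditions: Dess–Martin periodinane, NaHCO3, CH2Cl2, 0 °C → rt
Reagents that add atoms: none
Why: Dess–Martin oxidation of the secondary allylic alcohol under buffered, non-isomerising conditions removes the C8 stereocentre.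

Step 15
Reactants: 21 enone
Product: 22 diene (C7H2=C8(CH3)–C9=C10, 9E)
Conditions: Ph3PCH3Br, KHMDS, THF, 0 °C; then 21, 0 °C → rt
Reagents that add atoms: methyltriphenylphosphonium bromide, C[P+](c1ccccc1)(c1ccccc1)c1ccccc1.[Br-]
Why: Wittig methylenation of the methyl ketone with the pre-formed ylide and no excess base, so that the tetrasubstituted alkene is not disturbed through a dienolate.

Step 16
Reactants: 22 diene
Product: 24 C7 primary alcohol (C8 both epimers), via alkylborane 23 (not isolated)
Conditions: 9-BBN, THF, 0 °C → rt; then NaOH, H2O2, 0 °C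
Reagents that add atoms: hydrogen peroxide, OO
Why: Hydroboration–oxidation with bulky 9-BBN adds boron only to the terminal carbon of the 1,1-disubstituted alkene (anti-Markovnikov, much faster than at the tri- and tetrasubstituted alkenes); C8 forms as both epimers, which does not matter.

Step 17
Reactants: 24 C7 primary alcohol
Product: 25 hydroxy aldehyde (C5 aldehyde, C7 alcohol)
Conditions: PPTS (cat.), acetone–H2O (10:1), 50 °C
Reagents that add atoms: water, O
Why: Mild acid-catalysed acetal hydrolysis frees the C5 aldehyde while the secondary silyl ether and the PMB ether persist.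

Step 18
Reactants: 25 hydroxy aldehyde
Product: 26 dialdehyde (C5 and C7 aldehydes)
Conditions: Dess–Martin periodinane, NaHCO3, CH2Cl2, 0 °C; crude product used at once
Reagents that add atoms: none
Why: Dess–Martin oxidation under bicarbonate buffer gives the β,γ-unsaturated C7 aldehyde without migration of the C9=C10 bond.

Step 19
Reactants: 26 dialdehyde
Product: 27 (7E,9E)-silyl dienol ether aldehyde
Conditions: TBSOTf, Et3N, CH2Cl2, −78 → −40 °C
Reagents that add atoms: tert-butyldimethylsilyl trifluoromethanesulfonate, CC(C)(C)[Si](C)(C)OS(=O)(=O)C(F)(F)F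
Why: Soft enolisation (silyl triflate and amine) can only engage the C7 aldehyde, whose C8 hydrogen is α to the carbonyl and allylic, because the C5 aldehyde has no α-hydrogen; the C9=C10 geometry is carried over and the new C7=C8 bond should form mainly as the E isomer, which keeps the bulky C9 group away from the silyloxy group.

Step 20
Reactants: 27 silyl dienol ether aldehyde; 28 nitromethane
Product: 29 β-nitro alcohol (both C5 epimers)
Conditions: MeNO2 (excess), 1,1,3,3-tetramethylguanidine (cat.), THF, 0 °C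
Reagents that add atoms: none
Why: Henry (nitroaldol) addition to the non-enolisable neopentyl aldehyde under amine catalysis that the silyl dienol ether tolerates; the carbinol centre is lost in the next step.

Step 21
Reactants: 29 β-nitro alcohol
Product: 31 (5E,7E,9E,13E)-nitro triene, via mesylate 30 (not isolated)
Conditions: MsCl, i-Pr2NEt, CH2Cl2, −30 → 0 °C; rapid filtration through neutral alumina, kept cold
Reagents that add atoms: none
Why: Mesylation and base-induced E1cB elimination give the conjugated nitroalkene, the E isomer being strongly favoured next to quaternary C4.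

Step 22
Reactants: 31 nitro triene
Product: 32 6α-nitro-2α,7α-bis(tert-butyldimethylsilyloxy)-15-(4-methoxybenzyloxy)labda-8,13E-diene
Conditions: PhMe (5 mM), BHT, 2,6-di-tert-butyl-4-methylpyridine (cat.), 90–110 °C, sealed vessel
Reagents that add atoms: none
Why: Proposed new method: a thermal, concerted but asynchronous normal-demand [4+2] cycloaddition in which the nucleophilic, fully substituted diene terminus C10 bonds first to the electrophilic nitroalkene carbon C5 and C7 then closes onto C6; the closest known reaction type is the thermal intramolecular Diels–Alder reaction of (E)-1-nitro-1,7,9-decatrienes to trans-fused nitro-octalins, not yet shown with a tetrasubstituted diene terminus or a dienophile carbon next to a quaternary centre. Ring B closes as the six-membered cycloadduct ring (bonds C5–C10 and C6–C7) and ring A closes at the same time through the C1–C4 tether attached at the diene terminus (type 1 tether) as the second six-membered ring of a bicyclo[4.4.0] system. C5 and C6 follow from suprafacial addition to the E-nitroalkene (H5 and NO2 cis); C7 and C10 follow from suprafacial addition to the 7E,9E diene, whose outside groups (silyloxy and C1) end up cis (7α-OSi, 10β-methyl); the trans C5/C10 fusion and the 6α-nitro group follow from the endo-nitro, tether-exo transition state; the absolute sense comes from C2, whose silyloxy group sits equatorial on the chair-folded tether. The step needs reactivity (gem-dimethyl Thorpe–Ingold folding, electron-rich silyloxy diene against a strongly electron-poor nitroalkene), π-facial selectivity (an axial C2 substituent would clash with the axial C4 methyl and the C10 methyl) and trans fusion (endo preference of the nitro group). C6 is erased in the Nef step and C5 then lies next to the ketone, so a cis-fused by-product could still be equilibrated into the trans series.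

Step 23
Reactants: 32 nitro decalin
Product: 34 2α,7α-bis(tert-butyldimethylsilyloxy)-15-(4-methoxybenzyloxy)labda-8,13E-dien-6-one, via sodium nitronate 33 (not isolated)
Conditions: NaOMe, MeOH–THF, 0 °C; then aq. TiCl3, NH4OAc (pH 5–6), 0 °C → rt
Reagents that add atoms: water, O
Why: Nef reaction in its reductive variant: the nitronate is reduced by TiCl3 to the imine, which hydrolyses to the ketone under buffered conditions mild enough for the silyl ethers, leaving C5 and C7 untouched.

Step 24
Reactants: 34 6-ketone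
Product: 35 2α,7α-bis(tert-butyldimethylsilyloxy)-15-(4-methoxybenzyloxy)labda-8,13E-dien-6β-ol
Conditions: NaBH4, MeOH–THF, −20 → 0 °C
Reagents that add atoms: none
Why: Hydride reduction of the ketone; the β face of C6 is blocked by the two syn-axial methyl groups on C4 and C10, so hydride arrives from the α face and the axial 6β-alcohol results.

Step 25
Reactants: 35 6β-alcohol
Product: 36 15-(4-methoxybenzyloxy)labda-8,13E-diene-2α,6β,7α-triol
Conditions: TBAF, THF, rt → 45 °C
Reagents that add atoms: none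
Why: Fluoride desilylation removes both secondary silyl ethers; the PMB ether is inert to fluoride.

Step 26
Reactants: 36 triol
Product: 37 2α,6β,7α-triacetoxy-15-(4-methoxybenzyloxy)labda-8,13E-diene
Conditions: Ac2O, DMAP, Et3N, CH2Cl2, rt → 40 °C
Reagents that add atoms: acetic anhydride, CC(=O)OC(C)=O
Why: DMAP-catalysed acetylation of all three secondary alcohols, with warming for the hindered axial 6β-hydroxyl; the trans-diaxial O6 and O7 cannot exchange acyl groups.

Step 27
Reactants: 37 triacetate PMB ether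
Product: 38 2α,6β,7α-triacetoxylabda-8,13E-dien-15-ol (target)
Conditions: DDQ, CH2Cl2–pH 7 buffer, 0 °C
Reagents that add atoms: none
Why: Oxidative PMB ether cleavage by DDQ (electron transfer, then hydrolysis of the oxocarbenium ion) is orthogonal to the three acetates and frees the C15 alcohol.

**Compound list**
1 | but-3-yn-1-ol | C#CCCO | starting material
2 | tert-butyl(but-3-yn-1-yloxy)dimethylsilane | C#CCCO[Si](C)(C)C(C)(C)C | intermediate
3 | (E)-[4-(tert-butyldimethylsilyloxy)-2-methylbut-1-en-1-yl]dimethylalane | C[Al](C)/C=C(\C)CCO[Si](C)(C)C(C)(C)C | intermediate (not isolated)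
4 | lithium butyl[(E)-4-(tert-butyldimethylsilyloxy)-2-methylbut-1-en-1-yl]dimethylaluminate | [Li+].CCCC[Al-](C)(C)/C=C(\C)CCO[Si](C)(C)C(C)(C)C | intermediate (not isolated)
5 | (E)-5-(tert-butyldimethylsilyloxy)-3-methylpent-2-en-1-ol | OC/C=C(\C)CCO[Si](C)(C)C(C)(C)C | intermediate
6 | (E)-tert-butyl{[5-(4-methoxybenzyloxy)-3-methylpent-3-en-1-yl]oxy}dimethylsilane | COc1ccc(COC/C=C(\C)CCO[Si](C)(C)C(C)(C)C)cc1 | intermediate
7 | (E)-5-(4-methoxybenzyloxy)-3-methylpent-3-en-1-ol | COc1ccc(COC/C=C(\C)CCO)cc1 | intermediate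
8 | 1-({[(E)-5-bromo-3-methylpent-2-en-1-yl]oxy}methyl)-4-methoxybenzene | COc1ccc(COC/C=C(\C)CCBr)cc1 | intermediate
9 | 2,2-dimethylpent-4-enal | C=CCC(C)(C)C=O | starting material
10 | 5,5-dimethoxy-4,4-dimethylpent-1-ene | C=CCC(C)(C)C(OC)OC | intermediate
11 | rac-2-(3,3-dimethoxy-2,2-dimethylpropyl)oxirane | COC(OC)C(C)(C)CC1CO1 | intermediate
12 | (S)-2-(3,3-dimethoxy-2,2-dimethylpropyl)oxirane | COC(OC)C(C)(C)C[C@H]1CO1 | intermediate
13 | (4R)-7,7-dimethoxy-6,6-dimethylhept-1-yn-4-ol | COC(OC)C(C)(C)C[C@H](O)CC#C | intermediate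
14 | (4R)-4-(tert-butyldimethylsilyloxy)-7,7-dimethoxy-6,6-dimethylhept-1-yne | COC(OC)C(C)(C)C[C@H](O[Si](C)(C)C(C)(C)C)CC#C | intermediate
15 | lithium acetylide of 14 | COC(OC)C(C)(C)C[C@H](O[Si](C)(C)C(C)(C)C)CC#C[Li] | intermediate (not isolated)
16 | (6R)-6-(tert-butyldimethylsilyloxy)-9,9-dimethoxy-8,8-dimethylnon-3-yn-2-ol, both carbinol epimers | COC(OC)C(C)(C)C[C@H](O[Si](C)(C)C(C)(C)C)CC#CC(C)O | intermediate
17 | [(E)-5-(4-methoxybenzyloxy)-3-methylpent-3-en-1-yl]magnesium bromide | COc1ccc(COC/C=C(\C)CC[Mg]Br)cc1 | intermediate (not isolated)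
18 | cyclic alkenylmagnesium alkoxide (2,5-dihydro-1,2-oxamagnesole; Mg on C10, O on C8) | COC(OC)C(C)(C)C[C@H](O[Si](C)(C)C(C)(C)C)CC1=C(CC/C(C)=C/COCc2ccc(OC)cc2)C(C)O[Mg]1 | intermediate (not isolated)
19 | acyclic chain, C5 dimethyl acetal, 2-OTBS (C2 as in 14), (9Z)-10-iodo-9-ene with iodine cis to C8, 8-hydroxy (both epimers), (13E)-15-OPMB | COC(OC)C(C)(C)C[C@H](O[Si](C)(C)C(C)(C)C)C/C(I)=C(\CC/C(C)=C/COCc1ccc(OC)cc1)C(C)O | intermediate
20 | as 19 with methyl (C20) in place of iodine, (9E): C1 cis to C11, C20 cis to C8 | COC(OC)C(C)(C)C[C@H](O[Si](C)(C)C(C)(C)C)C/C(C)=C(\CC/C(C)=C/COCc1ccc(OC)cc1)C(C)O | intermediate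
21 | as 20 with C8 oxidised to the methyl ketone (9E-enone) | COC(OC)C(C)(C)C[C@H](O[Si](C)(C)C(C)(C)C)C/C(C)=C(\CC/C(C)=C/COCc1ccc(OC)cc1)C(C)=O | intermediate
22 | as 21 with C8=C7H2 in place of C8=O (isopropenyl diene, 9E) | COC(OC)C(C)(C)C[C@H](O[Si](C)(C)C(C)(C)C)C/C(C)=C(\CC/C(C)=C/COCc1ccc(OC)cc1)C(C)=C | intermediate
23 | B-alkyl-9-borabicyclo[3.3.1]nonane with boron on C7 | COC(OC)C(C)(C)C[C@H](O[Si](C)(C)C(C)(C)C)C/C(C)=C(\CC/C(C)=C/COCc1ccc(OC)cc1)C(C)CB1C2CCCC1CCC2 | intermediate (not isolated)
24 | C7 primary alcohol, C8 both epimers, C5 dimethyl acetal, 2-OTBS, (9E,13E), 15-OPMB | COC(OC)C(C)(C)C[C@H](O[Si](C)(C)C(C)(C)C)C/C(C)=C(\CC/C(C)=C/COCc1ccc(OC)cc1)C(C)CO | intermediate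
25 | as 24 with free C5 aldehyde | O=CC(C)(C)C[C@H](O[Si](C)(C)C(C)(C)C)C/C(C)=C(\CC/C(C)=C/COCc1ccc(OC)cc1)C(C)CO | intermediate
26 | C5,C7-dialdehyde, 2-OTBS, (9E,13E), 15-OPMB | O=CC(C)(C)C[C@H](O[Si](C)(C)C(C)(C)C)C/C(C)=C(\CC/C(C)=C/COCc1ccc(OC)cc1)C(C)C=O | intermediate
27 | C5 aldehyde with (7E,9E)-7-(tert-butyldimethylsilyloxy)-7,9-diene, 2-OTBS, (13E)-15-OPMB | O=CC(C)(C)C[C@H](O[Si](C)(C)C(C)(C)C)C/C(C)=C(CC/C(C)=C/COCc1ccc(OC)cc1)/C(C)=C/O[Si](C)(C)C(C)(C)C | intermediate
28 | nitromethane | C[N+](=O)[O-] | starting material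
29 | 6-nitro-5-hydroxy adduct of 27 (both C5 epimers) | [O-][N+](=O)CC(O)C(C)(C)C[C@H](O[Si](C)(C)C(C)(C)C)C/C(C)=C(CC/C(C)=C/COCc1ccc(OC)cc1)/C(C)=C/O[Si](C)(C)C(C)(C)C | intermediate
30 | C5 methanesulfonate of 29 | [O-][N+](=O)CC(OS(C)(=O)=O)C(C)(C)C[C@H](O[Si](C)(C)C(C)(C)C)C/C(C)=C(CC/C(C)=C/COCc1ccc(OC)cc1)/C(C)=C/O[Si](C)(C)C(C)(C)C | intermediate (not isolated)
31 | (5E,7E,9E,13E)-6-nitro-2,7-bis(tert-butyldimethylsilyloxy)-15-(4-methoxybenzyloxy) acyclic triene (key-step precursor) | [O-][N+](=O)/C=C/C(C)(C)C[C@H](O[Si](C)(C)C(C)(C)C)C/C(C)=C(CC/C(C)=C/COCc1ccc(OC)cc1)/C(C)=C/O[Si](C)(C)C(C)(C)C | intermediate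
32 | 6α-nitro-2α,7α-bis(tert-butyldimethylsilyloxy)-15-(4-methoxybenzyloxy)labda-8,13E-diene | CC(C)(C)[Si](C)(C)O[C@H]1CC(C)(C)[C@@H]2[C@@H]([N+](=O)[O-])[C@@H](O[Si](C)(C)C(C)(C)C)C(C)=C(CC/C(C)=C/COCc3ccc(OC)cc3)[C@@]2(C)C1 | intermediate
33 | sodium 6-nitronate of 32 | [Na+].CC(C)(C)[Si](C)(C)O[C@H]1CC(C)(C)[C@@H]2C(=[N+]([O-])[O-])[C@@H](O[Si](C)(C)C(C)(C)C)C(C)=C(CC/C(C)=C/COCc3ccc(OC)cc3)[C@@]2(C)C1 | intermediate (not isolated)
34 | 2α,7α-bis(tert-butyldimethylsilyloxy)-15-(4-methoxybenzyloxy)labda-8,13E-dien-6-one | CC(C)(C)[Si](C)(C)O[C@H]1CC(C)(C)[C@@H]2C(=O)[C@@H](O[Si](C)(C)C(C)(C)C)C(C)=C(CC/C(C)=C/COCc3ccc(OC)cc3)[C@@]2(C)C1 | intermediate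
35 | 2α,7α-bis(tert-butyldimethylsilyloxy)-15-(4-methoxybenzyloxy)labda-8,13E-dien-6β-ol | CC(C)(C)[Si](C)(C)O[C@H]1CC(C)(C)[C@@H]2[C@H](O)[C@@H](O[Si](C)(C)C(C)(C)C)C(C)=C(CC/C(C)=C/COCc3ccc(OC)cc3)[C@@]2(C)C1 | intermediate
36 | 15-(4-methoxybenzyloxy)labda-8,13E-diene-2α,6β,7α-triol | O[C@H]1CC(C)(C)[C@@H]2[C@H](O)[C@@H](O)C(C)=C(CC/C(C)=C/COCc3ccc(OC)cc3)[C@@]2(C)C1 | intermediate
37 | 2α,6β,7α-triacetoxy-15-(4-methoxybenzyloxy)labda-8,13E-diene | CC(=O)O[C@H]1CC(C)(C)[C@@H]2[C@H](OC(C)=O)[C@@H](OC(C)=O)C(C)=C(CC/C(C)=C/COCc3ccc(OC)cc3)[C@@]2(C)C1 | intermediate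
38 | 2α,6β,7α-triacetoxylabda-8,13E-dien-15-ol (CNP0305346.2) | CC(=O)O[C@H]1CC(C)(C)[C@@H]2[C@H](OC(C)=O)[C@@H](OC(C)=O)C(C)=C(CC/C(C)=C/CO)[C@@]2(C)C1 | target

**Step count**
Total: 27 steps (5 for the side chain, 22 for the main line). Longest linear sequence: 22 steps (steps 6–27, from 2,2-dimethylpent-4-enal 9).

**Steps most likely to fail**

1. Step 22 (intramolecular Diels–Alder). The cycloaddition may not take place because the C5–C10 bond joins a carbon next to quaternary C4 to a fully substituted diene terminus. The silyl dienol ether or the nitroalkene may decompose on prolonged heating, or endo/exo control may be poor.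

2. Step 23 (Nef reaction). The nitronate may expel the neighbouring C7 silyloxy group (β-elimination to a nitro diene), or the hindered imine may resist hydrolysis. Fallback without alkoxide base: starting from 32, reduce the nitro group to the ketoxime F1 with SnCl2, PhSH and Et3N. Then cleave the oxime F1 reductively with buffered aqueous TiCl3 to return to the route at 34.

3. Step 19 (selective enol silylation of the dialdehyde). The free C5 aldehyde may be attacked by the new dienol ether under silyl triflate activation (intramolecular aldol-type closure). The β,γ-unsaturated aldehyde may slip into conjugation, or the C7=C8 bond may form with poor E selectivity. Fallback with the order of events changed, so that the nitroalkene is in place before C7 is oxidised: starting from 25, protect the C7 alcohol (TESCl, imidazole) to give the triethylsilyl ether F2. A Henry addition of nitromethane gives the nitro alcohol F3, and MsCl with i-Pr2NEt gives the nitroalkene F4. The triethylsilyl group is removed selectively (PPTS, MeOH) to give the hydroxy nitroalkene F5. Buffered Dess–Martin oxidation gives the nitroalkene aldehyde F6, and TBSOTf with Et3N at −78 °C returns to the route at 31.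

**Further compounds**
F1 | step 23 | 6-oxime of ketone 34 | CC(C)(C)[Si](C)(C)O[C@H]1CC(C)(C)[C@@H]2C(=NO)[C@@H](O[Si](C)(C)C(C)(C)C)C(C)=C(CC/C(C)=C/COCc3ccc(OC)cc3)[C@@]2(C)C1
F2 | step 19 | C7 triethylsilyl ether of hydroxy aldehyde 25 | O=CC(C)(C)C[C@H](O[Si](C)(C)C(C)(C)C)C/C(C)=C(\CC/C(C)=C/COCc1ccc(OC)cc1)C(C)CO[Si](CC)(CC)CC
F3 | step 19 | 6-nitro-5-hydroxy adduct of F2 (both C5 epimers) | [O-][N+](=O)CC(O)C(C)(C)C[C@H](O[Si](C)(C)C(C)(C)C)C/C(C)=C(\CC/C(C)=C/COCc1ccc(OC)cc1)C(C)CO[Si](CC)(CC)CC
F4 | step 19 | (5E)-nitroalkene with C7 triethylsilyl ether | [O-][N+](=O)/C=C/C(C)(C)C[C@H](O[Si](C)(C)C(C)(C)C)C/C(C)=C(\CC/C(C)=C/COCc1ccc(OC)cc1)C(C)CO[Si](CC)(CC)CC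
F5 | step 19 | (5E)-nitroalkene with free C7 alcohol | [O-][N+](=O)/C=C/C(C)(C)C[C@H](O[Si](C)(C)C(C)(C)C)C/C(C)=C(\CC/C(C)=C/COCc1ccc(OC)cc1)C(C)CO
F6 | step 19 | (5E)-nitroalkene with C7 aldehyde | [O-][N+](=O)/C=C/C(C)(C)C[C@H](O[Si](C)(C)C(C)(C)C)C/C(C)=C(\CC/C(C)=C/COCc1ccc(OC)cc1)C(C)C=O
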